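**Retrosynthetic overview**
1. Ring B (C1 to C10) contains one CH2–CH2 unit, C3–C4. C3 adjoins the oxygen-bearing C2 and C4 is allylic to the Z C5=C6 alkene. C3 can therefore be a ketone/sulfone-stabilised carbanion and C4 a primary allylic chloride, so this bond is cut and ring B is closed last.
2. After closure, SmI2 removes the sulfone. An O14-directed Evans–Tishchenko reduction with butanal sets C2 and places the O14 butyrate, followed by O2 propionylation and release of O8/O9.
3. Ring C (C7, C8, C17, C19, O): the enolate of an (R)-4-methylbutyrolactone derivative is joined to the ring A C9 aldehyde (C8–C9 bond). The carbonyl is then moved from C7 to C19 through the lactol, Z-vinyllithium (C4 to C6) addition at C7, and oxidative lactonisation.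
4. Ring A (C1, C10 to C14) is made first by an enantioselective Diels–Alder reaction (C1–C14 and C10–C11 bonds). Epoxidation, bromide opening and E2 elimination then move the alkene to C11=C12 and place O13.
5. The rings are formed in the order A, C, B. Two safeguards apply: the sulfone is added to a C2 aldehyde, so no ester or lactone competes, and O8/O9 are tied as an acetonide, because a free O8–H lies 1,6 to C4 across the Z alkene and would close a dihydropyran.

Key step: step 27

Convention: C15 is the methyl on C1, C16 the methyl on C5, C18 the methyl on C17, C20 the methyl on C11. β is the face of ring A that carries C15 and α is the other face. TBS = tert-butyldimethylsilyl, TES = triethylsilyl, PMB = 4-methoxybenzyl, MOP = 2-methoxyprop-2-yl.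
Assumption: the antipodes of the chiral catalysts in steps 2 and 6 are named from the usual models. If the sense of induction is the reverse, the mirror-image catalyst is used.

Step 1
Reactants: 1 (E)-pent-2-enal
Product: 2 (1E,3E)-1-(tert-butyldimethylsilyloxy)penta-1,3-diene
Conditions: t-BuMe2SiOTf, Et3N, Et2O, 0 °C
Reagents that add atoms: tert-butyldimethylsilyl triflate, CC(C)(C)[Si](C)(C)OS(=O)(=O)C(F)(F)F
Why: Silyl dienol ether formation (O-silylation, then γ-deprotonation) should give mainly the E,E diene, and any Z isomers cannot reach the s-cis form and stay inert in step 2.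

Step 2
Reactants: 2 (1E,3E)-1-(tert-butyldimethylsilyloxy)penta-1,3-diene; 3 ethyl (E)-3-formylbut-2-enoate
Product: 4 ethyl (1S,2R,5S,6R)-5-(TBS-oxy)-6-formyl-2,6-dimethylcyclohex-3-ene-1-carboxylate (ring A: C15 β, formyl C2 α, ester C9 β on C10, C20 α, O14 α, alkene C12=C13)
Conditions: (R)-1-(2-methylphenyl)-3,3-diphenyltetrahydropyrrolo[1,2-c][1,3,2]oxazaborole activated with HN(SO2CF3)2 (15 mol %), CH2Cl2, –78 to –40 °C
Reagents that add atoms: none
Why: Diels–Alder reaction under chiral cationic oxazaborolidine catalysis, a known mode for α-methyl enals: boron binds the formyl oxygen, so the donor-activated diene terminus C11 bonds to C10 (β to the formyl group) and C14 to C1, the endo formyl group ends cis to O14 and C20 (all α), the E geometry of 3 places C9 trans to C2, and the shielded face of the bound enal fixes the absolute configuration at C1, C10 and C14.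

Step 3
Reactants: 4 Diels–Alder adduct; 5 methyl phenyl sulfone
Product: 8 C2 TES-oxy sulfone (C2 epimers), via (phenylsulfonyl)methyllithium 6 (not isolated), via C2 lithium alkoxide 7 (not isolated)
Conditions: 5, n-BuLi, THF, –78 °C; add 4, –78 °C; then Et3SiOTf, –78 to –20 °C
Reagents that add atoms: triethylsilyl triflate, CC[Si](CC)(CC)OS(=O)(=O)C(F)(F)F
Why: 1,2-Addition of the α-sulfonyl carbanion to the aldehyde is far faster than acylation by the hindered ethyl ester, silylation of 7 in the flask forestalls silyl migration from O14 and lactonisation, and the C2 carbinol centre is left uncontrolled because step 24 makes it the ketone.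

Step 4
Reactants: 8 C2 TES-oxy sulfone
Product: 9 C9 primary alcohol
Conditions: i-Bu2AlH (2.5 equiv), CH2Cl2, –78 to –20 °C
Reagents that add atoms: none
Why: Hydride reduction of the only ester, with silyl ethers, sulfone and alkene inert.

Step 5
Reactants: 9 C9 primary alcohol
Product: 10 ring A C9 aldehyde
Conditions: Dess–Martin periodinane, CH2Cl2, 0 to 23 °C
Reagents that add atoms: none
Why: Dess–Martin oxidation is neutral, so the equatorial C10 centre should not epimerise, and the C12=C13 alkene is too remote to move into conjugation.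

Step 6
Reactants: 11 4-methylfuran-2(5H)-one
Product: 12 (R)-4-methyldihydrofuran-2(3H)-one
Conditions: Ru(OAc)2[(S)-BINAP] (0.5 mol %), H2 (100 atm), MeOH, 50 °C
Reagents that add atoms: none
Why: Asymmetric hydrogenation of a β-substituted butenolide with a ruthenium BINAP catalyst is known, and the catalyst face sets C17.

Step 7
Reactants: 12 (R)-4-methyldihydrofuran-2(3H)-one
Product: 14 (3R,4S)-3-hydroxy-4-methyldihydrofuran-2(3H)-one, via lactone lithium enolate 13 (not isolated)
Conditions: LiN(i-Pr)2, THF, –78 °C; then 3-phenyl-2-(phenylsulfonyl)oxaziridine, –78 °C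
Reagents that add atoms: 3-phenyl-2-(phenylsulfonyl)oxaziridine, O=S(=O)(N1OC1c1ccccc1)c1ccccc1
Why: Davis enolate hydroxylation should occur trans to the methyl group, and this carbinol centre (C8) is planarised again in step 9.

Step 8
Reactants: 14 hydroxy lactone
Product: 15 MOP ether of 14
Conditions: 2-methoxypropene, pyridinium p-toluenesulfonate (2 mol %), CH2Cl2, 0 °C
Reagents that add atoms: 2-methoxypropene, COC(C)=C
Why: Acid-catalysed addition of the alcohol to the enol ether gives a base-stable, chelating acetal that already carries the carbon of the later acetonide.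

Step 9
Reactants: 15 MOP-protected lactone; 10 ring A C9 aldehyde
Product: 17 aldol adduct (C9 epimers), via alkoxylactone lithium enolate 16 (not isolated)
Conditions: 15, LiN(i-Pr)2, THF, –78 °C; then 10, –78 °C; pH 7 buffer
Reagents that add atoms: none
Why: Aldol addition of a lactone lithium enolate: the aldehyde should approach the planar enolate opposite the C17 methyl group, which sets C8 with C9 trans to C18, while the C9 carbinol may form as a mixture because steps 10 and 11 reset it.

Step 10
Reactants: 17 aldol adduct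
Product: 18 C9 ketone
Conditions: Dess–Martin periodinane, pyridine, CH2Cl2, 0 °C
Reagents that add atoms: none
Why: Buffered Dess–Martin oxidation converges both C9 epimers and spares the acid-labile MOP acetal, and C8 is quaternary so it cannot epimerise.

Step 11
Reactants: 18 C9 ketone
Product: 19 (9S)-alcohol
Conditions: Zn(BH4)2, Et2O, –30 °C
Reagents that add atoms: none
Why: Chelation-controlled reduction: zinc ties O9 to the acetal oxygen O8 so hydride passes the flat C7 carbonyl side, and the Felkin–Anh preference at C10 (quaternary C1 anti to hydride) selects the same face, which should give the 9S alcohol without touching the lactone.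

Step 12
Reactants: 19 (9S)-alcohol
Product: 20 O8/O9 acetonide
Conditions: pyridinium p-toluenesulfonate (5 mol %), CH2Cl2, 23 °C
Reagents that add atoms: none
Why: Intramolecular transacetalisation: the oxocarbenium ion formed from the MOP group by loss of methanol is trapped by the neighbouring O9–H, which masks both hydroxyls in one step without creating a new stereocentre.

Step 13
Reactants: 20 O8/O9 acetonide
Product: 21 12β,13β-epoxide
Conditions: mCPBA, CH2Cl2, 0 °C
Reagents that add atoms: 3-chloroperoxybenzoic acid, OOC(=O)c1cccc(Cl)c1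
Why: Prilezhaev epoxidation of the only alkene: the α face is blocked by the pseudoaxial O14 silyl ether and by C20 on the two allylic carbons, so oxygen should arrive on the β face.

Step 14
Reactants: 21 12β,13β-epoxide
Product: 22 12α-bromo-13β-alcohol
Conditions: LiBr, AcOH, THF, 23 °C
Reagents that add atoms: lithium bromide, [Li+].[Br-]
Why: Trans-diaxial epoxide opening (Fürst–Plattner rule): in the chair-like transition state that keeps C2, C9 and C20 equatorial, bromide enters axially at C12 from the α face, which is also the carbon farther from the electron-withdrawing O14, and C13 keeps its β oxygen.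

Step 15
Reactants: 22 12α-bromo-13β-alcohol
Product: 23 O13 TES ether
Conditions: Et3SiOTf, 2,6-lutidine, CH2Cl2, 0 °C
Reagents that add atoms: triethylsilyl triflate, CC[Si](CC)(CC)OS(=O)(=O)C(F)(F)F
Why: Silylation with the triflate reaches the axial alcohol and prevents re-closure to the epoxide under the base of step 16.

Step 16
Reactants: 23 O13 TES ether
Product: 24 ring A cyclohexene with C11=C12
Conditions: DBU, toluene, 100 °C
Reagents that add atoms: none
Why: E2 dehydrobromination: the axial 12α bromide has only one antiperiplanar hydrogen, the axial 11β-H, so the trisubstituted C11=C12 alkene should form, and C10, C13 and the non-enolisable lactone are untouched.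

Step 17
Reactants: 25 prop-2-yn-1-ol
Product: 27 (Z)-3-iodo-2-methylprop-2-en-1-ol, via cyclic vinylmagnesium alkoxide 26 (not isolated)
Conditions: MeMgBr (2.5 equiv), CuI (10 mol %), THF, –10 to 23 °C; then I2, –10 °C
Reagents that add atoms: methylmagnesium bromide, C[Mg]Br; iodine, II
Why: Alkoxide-directed, copper-catalysed anti carbomagnesiation gives the five-membered magnesacycle, and iodinolysis with retention fixes the Z geometry of the future C5=C6 alkene.

Step 18
Reactants: 27 (Z)-3-iodo-2-methylprop-2-en-1-ol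
Product: 28 PMB ether of 27
Conditions: NaH, 4-methoxybenzyl chloride, Bu4NI (cat.), THF, 0 to 23 °C
Reagents that add atoms: 4-methoxybenzyl chloride, COc1ccc(CCl)cc1
Why: Williamson etherification gives a non-silyl O4 group, which cannot migrate to carbon in the Z-vinyllithium and is removable later without acid, base or fluoride.

Step 19
Reactants: 24 ring A cyclohexene with C11=C12
Product: 29 C7 lactol
Conditions: i-Bu2AlH (1.2 equiv), CH2Cl2, –78 °C
Reagents that add atoms: none
Why: Partial lactone reduction: the aluminium lactolate next to the quaternary C8 does not collapse at –78 °C, so reduction should stop at the lactol.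

Step 20
Reactants: 29 C7 lactol; 28 PMB-protected Z-vinyl iodide
Product: 31 C7/C19 diol (7S), via Z-vinyllithium 30 (not isolated)
Conditions: 28 (4 equiv), t-BuLi (8 equiv), Et2O, –78 °C; then 29 in THF, –78 to –40 °C
Reagents that add atoms: none
Why: Iodine–lithium exchange with retention, then 1,2-addition to the ring-opened hydroxy aldehyde under Felkin–Anh control (O8 anti to the nucleophile, approach past the smaller C17 branch), should give 7S, while extra equivalents are consumed reversibly by the lactol O–H and the sulfone CH2, whose carbanion is stable at this temperature.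

Step 21
Reactants: 31 C7/C19 diol
Product: 33 ring C lactone, via C19 lactol 32 (not isolated)
Conditions: TEMPO (0.2 equiv), PhI(OAc)2 (2.5 equiv), CH2Cl2, 23 °C
Reagents that add atoms: none
Why: TEMPO-catalysed oxidative lactonisation picks the primary C19 alcohol, the aldehyde closes onto O7 and the lactol is oxidised again, and C18 already sits trans to C9, the more stable arrangement, so C17 should hold.

Step 22
Reactants: 33 ring C lactone
Product: 34 C2/C13 diol
Conditions: HF·pyridine, pyridine, THF, 0 to 23 °C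
Reagents that add atoms: none
Why: Selective desilylation: both triethylsilyl ethers are cleaved far faster than the TBS ether on the hindered O14, and acetonide, PMB ether and lactone are inert.

Step 23
Reactants: 34 C2/C13 diol
Product: 35 O13 butyrate
Conditions: butyric anhydride (1.3 equiv), Et3N, DMAP (cat.), CH2Cl2, –10 °C
Reagents that add atoms: butyric anhydride, CCCC(=O)OC(=O)CCC
Why: DMAP-catalysed acylation should take only the allylic O13–H, because the C2 carbinol is neopentylic and flanked by the sulfonylmethyl group.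

Step 24
Reactants: 35 O13 butyrate
Product: 36 β-keto sulfone
Conditions: Dess–Martin periodinane, CH2Cl2, 23 °C
Reagents that add atoms: none
Why: Dess–Martin oxidation of the remaining alcohol merges the C2 epimers into one β-keto sulfone under non-basic conditions.

Step 25
Reactants: 36 β-keto sulfone
Product: 37 Z-allylic alcohol
Conditions: DDQ, CH2Cl2–pH 7 buffer, 0 °C
Reagents that add atoms: none
Why: Oxidative PMB cleavage is orthogonal to the ester, lactone, acetonide, silyl ether and keto sulfone.

Step 26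
Reactants: 37 Z-allylic alcohol
Product: 39 seco β-keto sulfone with Z-allylic chloride, via allylic mesylate 38 (not isolated)
Conditions: MsCl, 2,4,6-collidine, LiCl, DMF, 0 °C
Reagents that add atoms: lithium chloride, [Li+].[Cl-]; methanesulfonyl chloride, CS(=O)(=O)Cl (its atoms stay only in 38)
Why: Mesylation and SN2 displacement by chloride at the primary allylic carbon avoid an allyl cation, so the Z geometry is kept, and collidine is too weak a base to deprotonate the keto sulfone.

Step 27
Reactants: 39 seco β-keto sulfone with Z-allylic chloride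
Product: 41 ring B C2 ketone C3 sulfone (C3 epimers), via caesium enolate 40 (not isolated)
Conditions: Cs2CO3 (3 equiv), DMF, 25 to 40 °C, 39 added by syringe pump (final about 1 mM)
Reagents that add atoms: none
Why: Cs2CO3 removes the C3 proton between the C2 ketone and the sulfone, by far the most acidic C–H in 39, and the soft enolate 40 displaces chloride from the primary allylic C4 in a direct SN2 step that forms C3–C4. The closest known reaction type is the high-dilution intramolecular alkylation of sulfone-stabilised carbanions by allylic halides used for ten-membered carbocycles. Ring B closes in a 10-exo-tet mode on a chain whose ends are held near each other by the trans C1/C10 substitution of ring A, the Z alkene, ring C and the acetonide. The only new stereocentre, C3, forms without control as an epimer mixture and disappears in step 28, and the Z geometry of C5=C6 is kept because no allyl cation or allyl metal species intervenes. The step needs C- over O-alkylation (soft carbanion and soft allylic chloride in DMF), SN2 over SN2′ (C4 is primary and open, whereas attack at C6 next to the substituted C7 would give a strained eight-membered ring) and cyclisation over oligomerisation (slow addition at high dilution). O8, which if free would reach C4 through a six-membered transition state, is locked in the acetonide, O14 is silylated so no β-hydroxy ketone meets the base, and C17–H is too weakly acidic for carbonate to start β-elimination.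

Step 28
Reactants: 41 ring B C2 ketone C3 sulfone
Product: 42 ring B C2 ketone
Conditions: SmI2 (3 equiv), THF–MeOH, –78 °C
Reagents that add atoms: none
Why: Reductive desulfonylation of a β-keto sulfone: electron transfer to the ketone expels benzenesulfinate, methanol protonates the samarium enolate, and esters, lactone, alkenes and silyl ether are not reduced at this temperature.

Step 29
Reactants: 42 ring B C2 ketone
Product: 43 14-hydroxy C2 ketone
Conditions: HF·pyridine, THF, 23 °C
Reagents that add atoms: none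
Why: Acidic fluoride removes the last silyl ether without the basic conditions that could trigger retro-aldol cleavage of the β-hydroxy ketone.

Step 30
Reactants: 43 14-hydroxy C2 ketone
Product: 45 (2S)-alcohol O14 butyrate, via butanal hemiacetal 44 (not isolated)
Conditions: butanal (6 equiv), SmI2 (0.3 equiv), THF, –10 °C
Reagents that add atoms: butanal, CCCC=O
Why: Evans–Tishchenko reaction: butanal forms a samarium-bound hemiacetal on O14 whose C–H is delivered intramolecularly to the C2 ketone through a chair transition state with C3 equatorial (anti to C14, gauche to C10 as ring B requires), which should give the 1,3-anti 2S alcohol and leave the oxidised aldehyde as the O14 butyrate.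

Step 31
Reactants: 45 (2S)-alcohol O14 butyrate
Product: 46 O2 propionate acetonide
Conditions: propionyl chloride, pyridine, DMAP (cat.), CH2Cl2, 0 to 23 °C
Reagents that add atoms: propionyl chloride, CCC(=O)Cl
Why: Acylation of the only free hydroxyl under weakly basic conditions should outrun butyrate migration from O14 to O2.

Step 32
Reactants: 46 O2 propionate acetonide
Product: 47 CNP0138989.1
Conditions: AcOH–H2O–THF (3:1:1), 45 °C
Reagents that add atoms: none
Why: Mild acetal hydrolysis of the crowded dioxolane frees O8–H and O9–H without ionising the allylic C7–O and C13–O bonds or cleaving the three esters.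

**Compound list**
1 | (E)-pent-2-enal | CC/C=C/C=O | starting material
2 | (1E,3E)-1-(TBS-oxy)penta-1,3-diene | C/C=C/C=C/O[Si](C)(C)C(C)(C)C | intermediate
3 | ethyl (E)-3-formylbut-2-enoate | CCOC(=O)/C=C(/C=O)C | starting material
4 | Diels–Alder adduct | CCOC(=O)[C@H]1[C@H](C)C=C[C@H](O[Si](C)(C)C(C)(C)C)[C@]1(C)C=O | intermediate
5 | methyl phenyl sulfone | CS(=O)(=O)c1ccccc1 | starting material
6 | (phenylsulfonyl)methyllithium | [Li]CS(=O)(=O)c1ccccc1 | intermediate
7 | C2 lithium alkoxide (C2 epimers) | CCOC(=O)[C@H]1[C@H](C)C=C[C@H](O[Si](C)(C)C(C)(C)C)[C@]1(C)C(O[Li])CS(=O)(=O)c2ccccc2 | intermediate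
8 | C2 TES-oxy sulfone (C2 epimers) | CCOC(=O)[C@H]1[C@H](C)C=C[C@H](O[Si](C)(C)C(C)(C)C)[C@]1(C)C(O[Si](CC)(CC)CC)CS(=O)(=O)c2ccccc2 | intermediate
9 | C9 primary alcohol | OC[C@H]1[C@H](C)C=C[C@H](O[Si](C)(C)C(C)(C)C)[C@]1(C)C(O[Si](CC)(CC)CC)CS(=O)(=O)c2ccccc2 | intermediate
10 | ring A C9 aldehyde | O=C[C@H]1[C@H](C)C=C[C@H](O[Si](C)(C)C(C)(C)C)[C@]1(C)C(O[Si](CC)(CC)CC)CS(=O)(=O)c2ccccc2 | intermediate
11 | 4-methylfuran-2(5H)-one | CC1=CC(=O)OC1 | starting material
12 | (R)-4-methyldihydrofuran-2(3H)-one | C[C@@H]1CC(=O)OC1 | intermediate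
13 | lithium enolate of 12 | C[C@@H]1C=C(O[Li])OC1 | intermediate
14 | (3R,4S)-3-hydroxy-4-methyldihydrofuran-2(3H)-one | C[C@@H]1[C@@H](O)C(=O)OC1 | intermediate
15 | MOP ether of 14 | C[C@@H]1[C@@H](OC(C)(C)OC)C(=O)OC1 | intermediate
16 | lithium enolate of 15 | C[C@@H]1C(OC(C)(C)OC)=C(O[Li])OC1 | intermediate
17 | aldol adduct (C9 epimers) | C[C@H]3COC(=O)[C@]3(OC(C)(C)OC)C(O)[C@H]1[C@H](C)C=C[C@H](O[Si](C)(C)C(C)(C)C)[C@]1(C)C(O[Si](CC)(CC)CC)CS(=O)(=O)c2ccccc2 | intermediate
18 | C9 ketone | C[C@H]3COC(=O)[C@]3(OC(C)(C)OC)C(=O)[C@H]1[C@H](C)C=C[C@H](O[Si](C)(C)C(C)(C)C)[C@]1(C)C(O[Si](CC)(CC)CC)CS(=O)(=O)c2ccccc2 | intermediate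
19 | (9S)-alcohol | C[C@H]3COC(=O)[C@]3(OC(C)(C)OC)[C@@H](O)[C@H]1[C@H](C)C=C[C@H](O[Si](C)(C)C(C)(C)C)[C@]1(C)C(O[Si](CC)(CC)CC)CS(=O)(=O)c2ccccc2 | intermediate
20 | O8/O9 acetonide | C[C@H]3COC(=O)[C@@]34OC(C)(C)O[C@H]4[C@H]1[C@H](C)C=C[C@H](O[Si](C)(C)C(C)(C)C)[C@]1(C)C(O[Si](CC)(CC)CC)CS(=O)(=O)c2ccccc2 | intermediate
21 | 12β,13β-epoxide | C[C@H]3COC(=O)[C@@]34OC(C)(C)O[C@H]4[C@H]1[C@H](C)[C@H]5O[C@H]5[C@H](O[Si](C)(C)C(C)(C)C)[C@]1(C)C(O[Si](CC)(CC)CC)CS(=O)(=O)c2ccccc2 | intermediate
22 | 12α-bromo-13β-alcohol | C[C@H]3COC(=O)[C@@]34OC(C)(C)O[C@H]4[C@H]1[C@H](C)[C@H](Br)[C@@H](O)[C@H](O[Si](C)(C)C(C)(C)C)[C@]1(C)C(O[Si](CC)(CC)CC)CS(=O)(=O)c2ccccc2 | intermediate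
23 | O13 TES ether | C[C@H]3COC(=O)[C@@]34OC(C)(C)O[C@H]4[C@H]1[C@H](C)[C@H](Br)[C@@H](O[Si](CC)(CC)CC)[C@H](O[Si](C)(C)C(C)(C)C)[C@]1(C)C(O[Si](CC)(CC)CC)CS(=O)(=O)c2ccccc2 | intermediate
24 | ring A cyclohexene with C11=C12 | C[C@H]3COC(=O)[C@@]34OC(C)(C)O[C@H]4[C@H]1C(C)=C[C@@H](O[Si](CC)(CC)CC)[C@H](O[Si](C)(C)C(C)(C)C)[C@]1(C)C(O[Si](CC)(CC)CC)CS(=O)(=O)c2ccccc2 | intermediate
25 | prop-2-yn-1-ol | C#CCO | starting material
26 | cyclic vinylmagnesium alkoxide | CC1=C[Mg]OC1 | intermediate
27 | (Z)-3-iodo-2-methylprop-2-en-1-ol | I/C=C(/C)CO | intermediate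
28 | PMB ether of 27 | I/C=C(/C)COCc1ccc(OC)cc1 | intermediate
29 | C7 lactol (anomers) | C[C@H]3COC(O)[C@@]34OC(C)(C)O[C@H]4[C@H]1C(C)=C[C@@H](O[Si](CC)(CC)CC)[C@H](O[Si](C)(C)C(C)(C)C)[C@]1(C)C(O[Si](CC)(CC)CC)CS(=O)(=O)c2ccccc2 | intermediate
30 | Z-vinyllithium | [Li]/C=C(/C)COCc1ccc(OC)cc1 | intermediate
31 | C7/C19 diol (7S) | C[C@@H](CO)[C@@]4([C@@H](O)/C=C(/C)COCc5ccc(OC)cc5)OC(C)(C)O[C@H]4[C@H]1C(C)=C[C@@H](O[Si](CC)(CC)CC)[C@H](O[Si](C)(C)C(C)(C)C)[C@]1(C)C(O[Si](CC)(CC)CC)CS(=O)(=O)c2ccccc2 | intermediate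
32 | C19 lactol (anomers) | C[C@H]3C(O)O[C@@H](/C=C(/C)COCc5ccc(OC)cc5)[C@@]34OC(C)(C)O[C@H]4[C@H]1C(C)=C[C@@H](O[Si](CC)(CC)CC)[C@H](O[Si](C)(C)C(C)(C)C)[C@]1(C)C(O[Si](CC)(CC)CC)CS(=O)(=O)c2ccccc2 | intermediate
33 | ring C lactone | C[C@H]3C(=O)O[C@@H](/C=C(/C)COCc5ccc(OC)cc5)[C@@]34OC(C)(C)O[C@H]4[C@H]1C(C)=C[C@@H](O[Si](CC)(CC)CC)[C@H](O[Si](C)(C)C(C)(C)C)[C@]1(C)C(O[Si](CC)(CC)CC)CS(=O)(=O)c2ccccc2 | intermediate
34 | C2/C13 diol (C2 epimers) | O[C@@H]1C=C(C)[C@H]([C@@H]4OC(C)(C)O[C@@]42[C@H](/C=C(/C)COCc5ccc(OC)cc5)OC(=O)[C@@H]2C)[C@@](C)(C(O)CS(=O)(=O)c3ccccc3)[C@H]1O[Si](C)(C)C(C)(C)C | intermediate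
35 | O13 butyrate (C2 epimers) | CCCC(=O)O[C@@H]1C=C(C)[C@H]([C@@H]4OC(C)(C)O[C@@]42[C@H](/C=C(/C)COCc5ccc(OC)cc5)OC(=O)[C@@H]2C)[C@@](C)(C(O)CS(=O)(=O)c3ccccc3)[C@H]1O[Si](C)(C)C(C)(C)C | intermediate
36 | β-keto sulfone | CCCC(=O)O[C@@H]1C=C(C)[C@H]([C@@H]4OC(C)(C)O[C@@]42[C@H](/C=C(/C)COCc5ccc(OC)cc5)OC(=O)[C@@H]2C)[C@@](C)(C(=O)CS(=O)(=O)c3ccccc3)[C@H]1O[Si](C)(C)C(C)(C)C | intermediate
37 | Z-allylic alcohol | CCCC(=O)O[C@@H]1C=C(C)[C@H]([C@@H]4OC(C)(C)O[C@@]42[C@H](/C=C(/C)CO)OC(=O)[C@@H]2C)[C@@](C)(C(=O)CS(=O)(=O)c3ccccc3)[C@H]1O[Si](C)(C)C(C)(C)C | intermediate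
38 | allylic mesylate | CCCC(=O)O[C@@H]1C=C(C)[C@H]([C@@H]4OC(C)(C)O[C@@]42[C@H](/C=C(/C)COS(C)(=O)=O)OC(=O)[C@@H]2C)[C@@](C)(C(=O)CS(=O)(=O)c3ccccc3)[C@H]1O[Si](C)(C)C(C)(C)C | intermediate
39 | seco β-keto sulfone with Z-allylic chloride | CCCC(=O)O[C@@H]1C=C(C)[C@H]([C@@H]4OC(C)(C)O[C@@]42[C@H](/C=C(/C)CCl)OC(=O)[C@@H]2C)[C@@](C)(C(=O)CS(=O)(=O)c3ccccc3)[C@H]1O[Si](C)(C)C(C)(C)C | intermediate
40 | caesium enolate of 39 | CCCC(=O)O[C@@H]1C=C(C)[C@H]([C@@H]4OC(C)(C)O[C@@]42[C@H](/C=C(/C)CCl)OC(=O)[C@@H]2C)[C@@](C)(C([O-])=CS(=O)(=O)c3ccccc3)[C@H]1O[Si](C)(C)C(C)(C)C.[Cs+] | intermediate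
41 | ring B C2 ketone C3 sulfone (C3 epimers) | CCCC(=O)O[C@@H]1C=C(C)[C@@H]2[C@@H]4OC(C)(C)O[C@@]43[C@H](/C=C(/C)CC(S(=O)(=O)c5ccccc5)C(=O)[C@@]2(C)[C@H]1O[Si](C)(C)C(C)(C)C)OC(=O)[C@@H]3C | intermediate
42 | ring B C2 ketone | CCCC(=O)O[C@@H]1C=C(C)[C@@H]2[C@@H]4OC(C)(C)O[C@@]43[C@H](/C=C(/C)CCC(=O)[C@@]2(C)[C@H]1O[Si](C)(C)C(C)(C)C)OC(=O)[C@@H]3C | intermediate
43 | 14-hydroxy C2 ketone | CCCC(=O)O[C@@H]1C=C(C)[C@@H]2[C@@H]4OC(C)(C)O[C@@]43[C@H](/C=C(/C)CCC(=O)[C@@]2(C)[C@H]1O)OC(=O)[C@@H]3C | intermediate
44 | butanal hemiacetal on O14 (drawn metal-free) | CCCC(=O)O[C@@H]1C=C(C)[C@@H]2[C@@H]4OC(C)(C)O[C@@]43[C@H](/C=C(/C)CCC(=O)[C@@]2(C)[C@H]1OC(O)CCC)OC(=O)[C@@H]3C | intermediate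
45 | (2S)-alcohol O14 butyrate | CCCC(=O)O[C@@H]1C=C(C)[C@@H]2[C@@H]4OC(C)(C)O[C@@]43[C@H](/C=C(/C)CC[C@H](O)[C@@]2(C)[C@H]1OC(=O)CCC)OC(=O)[C@@H]3C | intermediate
46 | O2 propionate acetonide | CCCC(=O)O[C@@H]1C=C(C)[C@@H]2[C@@H]4OC(C)(C)O[C@@]43[C@H](/C=C(/C)CC[C@H](OC(=O)CC)[C@@]2(C)[C@H]1OC(=O)CCC)OC(=O)[C@@H]3C | intermediate
47 | CNP0138989.1 | CCCC(=O)O[C@@H]1C=C(C)[C@@H]2[C@H](O)[C@@]3(O)[C@H](/C=C(/C)CC[C@H](OC(=O)CC)[C@@]2(C)[C@H]1OC(=O)CCC)OC(=O)[C@@H]3C | target

**Total step count:** 32.
**Longest linear sequence:** 27 steps (1 to 5, 9 to 16, 19 to 32).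

**Steps most likely to fail**

Step 27 (ring B closure). Ring closure against transannular strain may be slower than intermolecular alkylation, or the enolate may alkylate on oxygen. The fallback sets out from allylic alcohol 37 and returns at 41. Compound 37 is added slowly to cyanomethylenetributylphosphorane in toluene at 90 °C under high dilution. The alcohol is activated in the flask as an alkoxyphosphonium ion, and the carbanion formed from the reagent deprotonates the keto sulfone, which then attacks C4 in a Mitsunobu-type C-alkylation. No chloride and no carbonate base are used, and the same C3–C4 bond is formed by SN2. This fallback makes no compound outside the list (F0).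

Step 9 (aldol). The hindered aldehyde may be enolised rather than attacked, or the aldolate may revert. The fallback sets out from aldehyde 10 and returns at ketone 18. Pinnick oxidation (NaClO2, NaH2PO4, 2-methylbut-2-ene) gives the ring A C9 carboxylic acid F1. 1-Chloro-N,N,2-trimethylprop-1-en-1-amine converts it under neutral conditions into the ring A C9 acid chloride F2. This acylates enolate 16 on carbon at –78 °C in an irreversible Claisen-type step, again opposite the C17 methyl group, and the oxidation of step 10 is no longer needed.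

Step 2 (Diels–Alder). An uncatalysed background reaction, or acid-induced decay of the silyl dienol ether, may erode enantio- and endo selectivity. The fallback sets out from 2 and 3 and returns at 4. The cycloaddition is run thermally in toluene and gives 4 together with its mirror image ent-4 F3. The mixture is condensed with (1R,2R)-N,N′-dimethyl-1,2-diphenylethane-1,2-diamine to give the imidazolidine of 4 F4 and the imidazolidine of ent-4 F5. Because the diamine is C2-symmetric, no stereocentre is added. The two diastereomers are separated by chromatography, and mild aqueous acid hydrolysis of F4 returns enantiopure 4.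

**Further compounds**
F0 | step 27 | none | none
F1 | step 9 | ring A C9 carboxylic acid | OC(=O)[C@H]1[C@H](C)C=C[C@H](O[Si](C)(C)C(C)(C)C)[C@]1(C)C(O[Si](CC)(CC)CC)CS(=O)(=O)c2ccccc2
F2 | step 9 | ring A C9 acid chloride | ClC(=O)[C@H]1[C@H](C)C=C[C@H](O[Si](C)(C)C(C)(C)C)[C@]1(C)C(O[Si](CC)(CC)CC)CS(=O)(=O)c2ccccc2
F3 | step 2 | ent-4 | CCOC(=O)[C@@H]1[C@@H](C)C=C[C@@H](O[Si](C)(C)C(C)(C)C)[C@@]1(C)C=O
F4 | step 2 | imidazolidine of 4 | CCOC(=O)[C@H]1[C@H](C)C=C[C@H](O[Si](C)(C)C(C)(C)C)[C@]1(C)C2N(C)[C@H](c3ccccc3)[C@@H](c3ccccc3)N2C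
F5 | step 2 | imidazolidine of ent-4 | CCOC(=O)[C@@H]1[C@@H](C)C=C[C@@H](O[Si](C)(C)C(C)(C)C)[C@@]1(C)C2N(C)[C@H](c3ccccc3)[C@@H](c3ccccc3)N2C
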